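The flavonol is disconnected on both sides of C2 of ring C. C2 is bonded only to O1, to the oxygen-bearing C3 and to C1' of ring B and stands at ketone oxidation level, so one molecule of carbon monoxide can supply it. A palladium-catalysed carbonylative alpha-arylation joins a ring A benzyloxymethyl ketone, a ring B aryl iodide and CO in one operation, creating the C1'–C2 and C2–C3 bonds and the complete 2-benzyloxy-1,3-diketone. The ketone precursor carries the future O1 as a methoxymethyl ether, the future 5-OH as a methyl ether and the C3 oxygen as a benzyl ether; acid-induced ring closure, chelation-directed 5-O-demethylation and hydrogenolysis finish the target.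

Key step: step 10

Remark on the chemistry: direct C-acylation of free 3,4,5-trimethoxyphenol would enter next to the hydroxyl group and lead to a 5,6,7-trioxygenated chromone. The 5,7,8 pattern of the target needs 1-(2-hydroxy-3,4,6-trimethoxyphenyl)ethan-1-one, so the phenol is O-methylated first and the crowded ortho-methoxy group is cleaved during the acylation (step 2). Compound 2 can also be purchased, which would remove step 1. The target has no stereocentre. Diketone 21 is drawn in its diketo form although it should be partly enolized.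

Step 1
Reactants: 1 3,4,5-trimethoxyphenol
Product: 2 1,2,3,5-tetramethoxybenzene
Conditions: MeI, K2CO3, acetone, reflux
Reagents that add atoms: iodomethane, CI
Why: Williamson O-methylation of the phenoxide is unambiguous and gives a symmetric arene whose two free ring positions are equivalent.

Step 2
Reactants: 2 1,2,3,5-tetramethoxybenzene
Product: 4 1-(2-hydroxy-3,4,6-trimethoxyphenyl)ethan-1-one, via 2,3,4,6-tetramethoxyacetophenone 3 (not isolated)
Conditions: AcCl, AlCl3, CH2Cl2, 0 °C to rt; then ice, aq. HCl
Reagents that add atoms: acetyl chloride, CC(=O)Cl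
Why: Friedel–Crafts acylation can only enter one of the two equivalent positions, and the AlCl3 chelate of the ketone should then lose the ortho-methyl group wedged between the acyl group and a neighbouring methoxy group (Lewis acid ether cleavage), so the hydroxyl appears at the future O1 while the unhindered ortho-methoxy group, the future 5-oxygen, stays.

Step 3
Reactants: 4 1-(2-hydroxy-3,4,6-trimethoxyphenyl)ethan-1-one
Product: 5 1-[3,4,6-trimethoxy-2-(methoxymethoxy)phenyl]ethan-1-one
Conditions: NaH, MOMCl, DMF, 0 °C to rt
Reagents that add atoms: chloromethyl methyl ether, COCCl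
Why: Williamson-type alkylation of the sodium phenoxide by the reactive chloromethyl ether overcomes the hydrogen bond to the ketone and installs an acetal that tolerates base, peracid and palladium but falls to acid.

Step 4
Reactants: 5 1-[3,4,6-trimethoxy-2-(methoxymethoxy)phenyl]ethan-1-one
Product: 9 2-hydroxy-1-[3,4,6-trimethoxy-2-(methoxymethoxy)phenyl]ethan-1-one, via trimethylsilyl enol ether 6 (not isolated), via silyloxy epoxide 7 (not isolated), via alpha-silyloxy ketone 8 (not isolated)
Conditions: LiN(SiMe3)2, Me3SiCl, THF, −78 °C; then mCPBA, NaHCO3, CH2Cl2, 0 °C; then K2CO3 (cat.), MeOH, 0 °C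
Reagents that add atoms: 3-chloroperoxybenzoic acid, O=C(OO)c1cccc(Cl)c1
Why: Rubottom oxidation, in which the methyl group is the only enolizable position, the enol silane is epoxidized faster than the arene or the ketone reacts, and silyl migration followed by methanolysis should deliver the primary ketol.

Step 5
Reactants: 9 2-hydroxy-1-[3,4,6-trimethoxy-2-(methoxymethoxy)phenyl]ethan-1-one
Product: 10 2-(benzyloxy)-1-[3,4,6-trimethoxy-2-(methoxymethoxy)phenyl]ethan-1-one
Conditions: BnBr, Ag2O, CH2Cl2, rt, dark
Reagents that add atoms: benzyl bromide, BrCc1ccccc1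
Why: Ag2O-assisted Williamson benzylation runs under essentially neutral conditions, so the ketol should not enolize or rearrange and the acetal is untouched.

Step 6
Reactants: 11 3,5-dihydroxy-4-methoxybenzoic acid
Product: 12 benzyl 3,5-bis(benzyloxy)-4-methoxybenzoate
Conditions: BnBr, K2CO3, DMF, 60 °C
Reagents that add atoms: benzyl bromide, BrCc1ccccc1
Why: exhaustive SN2 benzylation (Williamson etherification of both phenoxides and alkylation of the carboxylate) needs no selectivity because all three acidic sites are to be capped.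

Step 7
Reactants: 12 benzyl 3,5-bis(benzyloxy)-4-methoxybenzoate
Product: 13 3,5-bis(benzyloxy)-4-methoxybenzoic acid
Conditions: NaOH, THF–MeOH–H2O, 60 °C; then aq. HCl
Reagents that add atoms: sodium hydroxide, [Na+].[OH-]
Why: saponification cleaves only the ester by acyl–oxygen fission, since aryl benzyl and methyl ethers are inert to hydroxide.

Step 8
Reactants: 13 3,5-bis(benzyloxy)-4-methoxybenzoic acid
Product: 16 tert-butyl N-[3,5-bis(benzyloxy)-4-methoxyphenyl]carbamate, via acyl azide 14 (not isolated), via aryl isocyanate 15 (not isolated)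
Conditions: DPPA, Et3N, t-BuOH–toluene, 90 °C
Reagents that add atoms: diphenylphosphoryl azide, [N-]=[N+]=NP(=O)(Oc1ccccc1)Oc1ccccc1; tert-butanol, CC(C)(C)O
Why: Curtius rearrangement, in which the acyl azide loses N2 with migration of the aryl group to nitrogen and the isocyanate is trapped by tert-butanol, so nitrogen lands exactly on the former carboxyl-bearing ring carbon.

Step 9
Reactants: 16 tert-butyl N-[3,5-bis(benzyloxy)-4-methoxyphenyl]carbamate
Product: 19 1,3-bis(benzyloxy)-5-iodo-2-methoxybenzene, via anilinium tosylate 17 (not isolated), via arenediazonium tosylate 18 (not isolated)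
Conditions: TsOH·H2O, MeCN, 60 °C; then NaNO2, KI, H2O, 10 °C to rt
Reagents that add atoms: potassium iodide, [K+].[I-]
Why: acidolysis of the carbamate, diazotization and copper-free Sandmeyer-type displacement of N2 by iodide should place iodine at the position meta to both benzyloxy groups, which electrophilic iodination of the ring would not reach.

Step 10
Reactants: 10 2-(benzyloxy)-1-[3,4,6-trimethoxy-2-(methoxymethoxy)phenyl]ethan-1-one; 19 1,3-bis(benzyloxy)-5-iodo-2-methoxybenzene; 20 carbon monoxide
Product: 21 racemic 2-(benzyloxy)-1-[3,5-bis(benzyloxy)-4-methoxyphenyl]-3-[3,4,6-trimethoxy-2-(methoxymethoxy)phenyl]propane-1,3-dione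
Conditions: Pd(OAc)2 (5 mol %), Xantphos (5 mol %), CO (1 atm), MgCl2, Et3N, 1,4-dioxane, 80 °C
Reagents that add atoms: none
Why: Pd(OAc)2 is reduced in the flask to a zerovalent palladium–Xantphos complex that inserts into the C–I bond of 19, and CO then inserts into the aryl–palladium bond to give an aroyl complex of divalent palladium. Et3N and MgCl2 turn ketone 10 into a magnesium enolate chelated through the carbonyl and benzyloxy oxygens; this enolate binds to palladium through carbon and reductive elimination forms the C2–C3 bond after the C1'–C2 bond and returns zerovalent palladium. The closest known reaction type is the palladium-catalysed carbonylative alpha-arylation of ketones by aryl iodides to 1,3-diketones, applied here to an alpha-alkoxy aryl ketone. No ring is closed, and the one new stereocentre (the benzyloxy-bearing carbon) forms without control as a racemate, which is harmless because it becomes the sp2 carbon C3 in step 11. The step needs C- rather than O-acylation, a single acylation and carbonylative rather than direct arylation: the chelated magnesium enolate reacts through carbon, the product is withdrawn as its stabilized magnesium diketonate and is a hindered tertiary carbon acid, and the CO atmosphere together with the wide-bite-angle ligand should make CO insertion faster than enolate capture by the arylpalladium species. The methoxymethyl ether keeps the ring A phenol from being aroylated at oxygen, and the two ortho substituents shield the ketone carbonyl from self-condensation.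

Step 11
Reactants: 21 racemic 2-(benzyloxy)-1-[3,5-bis(benzyloxy)-4-methoxyphenyl]-3-[3,4,6-trimethoxy-2-(methoxymethoxy)phenyl]propane-1,3-dione
Product: 24 3-(benzyloxy)-2-[3,5-bis(benzyloxy)-4-methoxyphenyl]-5,7,8-trimethoxy-4H-chromen-4-one, via free phenol diketone 22 (not isolated), via cyclic hemiketal 23 (not isolated)
Conditions: conc. HCl, MeOH–THF, 60 °C
Reagents that add atoms: none
Why: acid-catalysed acetal cleavage frees the phenol, which adds to the ring B aroyl carbonyl (6-exo-trig, the only feasible closure, forming O1–C2), and the hemiketal dehydrates to the aromatic 4-pyranone in the classical cyclodehydration of 2-hydroxyphenyl 1,3-diketones to flavones, while benzyl and methyl ethers are stable.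

Step 12
Reactants: 24 3-(benzyloxy)-2-[3,5-bis(benzyloxy)-4-methoxyphenyl]-5,7,8-trimethoxy-4H-chromen-4-one
Product: 25 3-(benzyloxy)-2-[3,5-bis(benzyloxy)-4-methoxyphenyl]-5-hydroxy-7,8-dimethoxy-4H-chromen-4-one
Conditions: AlCl3, MeCN, 0 °C to rt; then aq. HCl
Reagents that add atoms: none
Why: chelation-directed Lewis acid ether cleavage, in which AlCl3 is held in a six-membered chelate between the C4 carbonyl and the peri 5-methoxy oxygen so that chloride removes only that methyl group, while the 7-, 8- and 4'-methoxy groups cannot chelate and the benzyl ethers should survive the nitrile-moderated reagent.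

Step 13
Reactants: 25 3-(benzyloxy)-2-[3,5-bis(benzyloxy)-4-methoxyphenyl]-5-hydroxy-7,8-dimethoxy-4H-chromen-4-one
Product: 26 2-(3,5-dihydroxy-4-methoxyphenyl)-3,5-dihydroxy-7,8-dimethoxy-4H-chromen-4-one
Conditions: H2 (1 atm), 10% Pd/C, THF–MeOH, rt
Reagents that add atoms: none
Why: catalytic hydrogenolysis cleaves the three benzyl C–O bonds under conditions that leave the fully substituted C2=C3 bond of the chromone and the methyl ethers untouched.

Compound list
1 | 3,4,5-trimethoxyphenol | COc1cc(O)cc(OC)c1OC | starting material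
2 | 1,2,3,5-tetramethoxybenzene | COc1cc(OC)c(OC)c(OC)c1 | intermediate
3 | 1-(2,3,4,6-tetramethoxyphenyl)ethan-1-one (2,3,4,6-tetramethoxyacetophenone) | CC(=O)c1c(OC)cc(OC)c(OC)c1OC | intermediate (not isolated)
4 | 1-(2-hydroxy-3,4,6-trimethoxyphenyl)ethan-1-one | CC(=O)c1c(OC)cc(OC)c(OC)c1O | intermediate
5 | 1-[3,4,6-trimethoxy-2-(methoxymethoxy)phenyl]ethan-1-one | COCOc1c(OC)c(OC)cc(OC)c1C(C)=O | intermediate
6 | trimethyl({1-[3,4,6-trimethoxy-2-(methoxymethoxy)phenyl]ethenyl}oxy)silane | COCOc1c(OC)c(OC)cc(OC)c1C(=C)O[Si](C)(C)C | intermediate (not isolated)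
7 | racemic trimethyl({2-[3,4,6-trimethoxy-2-(methoxymethoxy)phenyl]oxiran-2-yl}oxy)silane | COCOc1c(OC)c(OC)cc(OC)c1C1(CO1)O[Si](C)(C)C | intermediate (not isolated)
8 | 1-[3,4,6-trimethoxy-2-(methoxymethoxy)phenyl]-2-[(trimethylsilyl)oxy]ethan-1-one | COCOc1c(OC)c(OC)cc(OC)c1C(=O)CO[Si](C)(C)C | intermediate (not isolated)
9 | 2-hydroxy-1-[3,4,6-trimethoxy-2-(methoxymethoxy)phenyl]ethan-1-one | COCOc1c(OC)c(OC)cc(OC)c1C(=O)CO | intermediate
10 | 2-(benzyloxy)-1-[3,4,6-trimethoxy-2-(methoxymethoxy)phenyl]ethan-1-one | COCOc1c(OC)c(OC)cc(OC)c1C(=O)COCc1ccccc1 | intermediate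
11 | 3,5-dihydroxy-4-methoxybenzoic acid | COc1c(O)cc(C(=O)O)cc1O | starting material
12 | benzyl 3,5-bis(benzyloxy)-4-methoxybenzoate | COc1c(OCc2ccccc2)cc(C(=O)OCc2ccccc2)cc1OCc1ccccc1 | intermediate
13 | 3,5-bis(benzyloxy)-4-methoxybenzoic acid | COc1c(OCc2ccccc2)cc(C(=O)O)cc1OCc1ccccc1 | intermediate
14 | 3,5-bis(benzyloxy)-4-methoxybenzoyl azide | COc1c(OCc2ccccc2)cc(C(=O)N=[N+]=[N-])cc1OCc1ccccc1 | intermediate (not isolated)
15 | 1,3-bis(benzyloxy)-5-isocyanato-2-methoxybenzene | COc1c(OCc2ccccc2)cc(N=C=O)cc1OCc1ccccc1 | intermediate (not isolated)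
16 | tert-butyl N-[3,5-bis(benzyloxy)-4-methoxyphenyl]carbamate | COc1c(OCc2ccccc2)cc(NC(=O)OC(C)(C)C)cc1OCc1ccccc1 | intermediate
17 | 3,5-bis(benzyloxy)-4-methoxyanilinium 4-methylbenzenesulfonate | COc1c(OCc2ccccc2)cc([NH3+])cc1OCc1ccccc1.Cc1ccc(cc1)S(=O)(=O)[O-] | intermediate (not isolated)
18 | 3,5-bis(benzyloxy)-4-methoxybenzenediazonium 4-methylbenzenesulfonate | COc1c(OCc2ccccc2)cc([N+]#N)cc1OCc1ccccc1.Cc1ccc(cc1)S(=O)(=O)[O-] | intermediate (not isolated)
19 | 1,3-bis(benzyloxy)-5-iodo-2-methoxybenzene | COc1c(OCc2ccccc2)cc(I)cc1OCc1ccccc1 | intermediate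
20 | carbon monoxide | [C-]#[O+] | starting material
21 | racemic 2-(benzyloxy)-1-[3,5-bis(benzyloxy)-4-methoxyphenyl]-3-[3,4,6-trimethoxy-2-(methoxymethoxy)phenyl]propane-1,3-dione | COCOc1c(OC)c(OC)cc(OC)c1C(=O)C(OCc1ccccc1)C(=O)c1cc(OCc2ccccc2)c(OC)c(OCc2ccccc2)c1 | intermediate
22 | racemic 2-(benzyloxy)-1-[3,5-bis(benzyloxy)-4-methoxyphenyl]-3-(2-hydroxy-3,4,6-trimethoxyphenyl)propane-1,3-dione | COc1cc(OC)c(C(=O)C(OCc2ccccc2)C(=O)c2cc(OCc3ccccc3)c(OC)c(OCc3ccccc3)c2)c(O)c1OC | intermediate (not isolated)
23 | 3-(benzyloxy)-2-[3,5-bis(benzyloxy)-4-methoxyphenyl]-2-hydroxy-5,7,8-trimethoxy-2,3-dihydro-4H-chromen-4-one (racemic mixture of diastereomers) | COc1cc(OC)c2c(c1OC)OC(O)(c1cc(OCc3ccccc3)c(OC)c(OCc3ccccc3)c1)C(OCc1ccccc1)C2=O | intermediate (not isolated)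
24 | 3-(benzyloxy)-2-[3,5-bis(benzyloxy)-4-methoxyphenyl]-5,7,8-trimethoxy-4H-chromen-4-one | COc1cc(OC)c2c(=O)c(OCc3ccccc3)c(-c3cc(OCc4ccccc4)c(OC)c(OCc4ccccc4)c3)oc2c1OC | intermediate
25 | 3-(benzyloxy)-2-[3,5-bis(benzyloxy)-4-methoxyphenyl]-5-hydroxy-7,8-dimethoxy-4H-chromen-4-one | COc1cc(O)c2c(=O)c(OCc3ccccc3)c(-c3cc(OCc4ccccc4)c(OC)c(OCc4ccccc4)c3)oc2c1OC | intermediate
26 | 2-(3,5-dihydroxy-4-methoxyphenyl)-3,5-dihydroxy-7,8-dimethoxy-4H-chromen-4-one | COc1cc(O)c2c(=O)c(O)c(-c3cc(O)c(OC)c(O)c3)oc2c1OC | target

Total step count: 13.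
Longest linear sequence: 9 steps (steps 1–5 and 10–13, from 3,4,5-trimethoxyphenol). The ring B branch (steps 6–9) joins at step 10.

Steps most likely to fail

Step 10. The hindered, only softly enolized ketone may capture the aroylpalladium intermediate too slowly. In that case CO-free alpha-arylation, acylation of the enolate at oxygen or consumption of the iodide by traces of water could take over. The fallback reaches the same diketone by a classical Claisen-type C-acylation. Acid 13 would be converted with oxalyl chloride and catalytic DMF in CH2Cl2 into 3,5-bis(benzyloxy)-4-methoxybenzoyl chloride F1. Ketone 10 would then be acylated by it under soft enolization (MgBr2·OEt2, i-Pr2NEt, CH2Cl2, rt). This fallback sets out from 10 and 13 and returns to the route at 21.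

Step 12. The Lewis acid may also attack the benzyl ethers, since the 3-O-benzyl group sits next to the same carbonyl, or cleave methyl ethers that are not chelated. Either would give mixtures of partly dealkylated flavones. The fallback reverses the order so that no benzyl ether is present when the Lewis acid is used. Hydrogenolysis of 24 (H2, Pd/C, THF–MeOH) should give 2-(3,5-dihydroxy-4-methoxyphenyl)-3-hydroxy-5,7,8-trimethoxy-4H-chromen-4-one F2. BCl3 in CH2Cl2 (−20 to 0 °C, then aqueous work-up) would then bind the free hydroxyls as borate esters and cleave only the chelated 5-methyl ether. This fallback sets out from 24 and returns at 26.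

Step 4. The peracid may oxidize the electron-rich ring or insert into the aryl ketone (Baeyer–Villiger) in competition with epoxidation, or the enol silane may hydrolyse back to 5. The ketol 9 is also the most delicate substrate of the benzylation that follows. The fallback brings in the benzyloxy group by carbenoid O–H insertion and needs no oxidant. Ketone 5 would be trifluoroacetylated (LiN(SiMe3)2, CF3CO2CH2CF3, THF, −78 °C) to 4,4,4-trifluoro-1-[3,4,6-trimethoxy-2-(methoxymethoxy)phenyl]butane-1,3-dione F3. Diazo transfer with loss of the trifluoroacetyl group (MsN3, Et3N, H2O, MeCN) should give 2-diazo-1-[3,4,6-trimethoxy-2-(methoxymethoxy)phenyl]ethan-1-one F4. Decomposition of F4 by catalytic Rh2(OAc)4 in CH2Cl2 in the presence of excess benzyl alcohol would give 10 directly. This fallback sets out from 5 and returns at 10, by-passing steps 4 and 5.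

Further compounds
F1 | step 10 | 3,5-bis(benzyloxy)-4-methoxybenzoyl chloride | COc1c(OCc2ccccc2)cc(C(Cl)=O)cc1OCc1ccccc1
F2 | step 12 | 2-(3,5-dihydroxy-4-methoxyphenyl)-3-hydroxy-5,7,8-trimethoxy-4H-chromen-4-one | COc1cc(OC)c2c(=O)c(O)c(-c3cc(O)c(OC)c(O)c3)oc2c1OC
F3 | step 4 | 4,4,4-trifluoro-1-[3,4,6-trimethoxy-2-(methoxymethoxy)phenyl]butane-1,3-dione | COCOc1c(OC)c(OC)cc(OC)c1C(=O)CC(=O)C(F)(F)F
F4 | step 4 | 2-diazo-1-[3,4,6-trimethoxy-2-(methoxymethoxy)phenyl]ethan-1-one | COCOc1c(OC)c(OC)cc(OC)c1C(=O)C=[N+]=[N-]
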